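If the solid substrate held the solution at saturation, 2.1 mM, the coupling in this flask was a pseudo-first-order decay of partner, and I began from that.

solid substrate 27 mM; partner 24.3 mM; protic impurity 8.10 mM; time 10 d

    solid substrate ⇌ dissolved substrate, rate k1*(cs1 - [dissolved substrate]) while solid is left; crystals form when [dissolved substrate] > cs1 (cs1 = 2.1 mM, k1 = 4.5 × 10⁻⁴ s⁻¹)
    dissolved substrate + partner ⇌ target (K2 = 870 L mol⁻¹, k2 = 2.6 × 10⁻⁴ L mol⁻¹ s⁻¹)
    dissolved substrate + target → side product (k3 = 9.0 × 10⁻⁵ L mol⁻¹ s⁻¹)
    solid product ⇌ target, rate k4*(cs4 - [target]) while solid is left; crystals form when [target] > cs4 (cs4 = 9.2 mM, k4 = 1.4 × 10⁻⁴ s⁻¹)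
    target ⇌ isomer of the product (K5 = 3.1, k5 = 3.3 × 10⁻⁵ s⁻¹)
    partner + protic impurity → quenched reagent (k6 = 3.6 × 10⁻⁴ L mol⁻¹ s⁻¹)

- in percentages every species weighs as the solid substrate in it: one side product counts as two
- for target the solid product is counted in
- as a solid, counted per litre of solution: solid substrate, solid product
- at the start none of the solid substrate is in solution
- run time (flask): 10 d

- target and solid product together at 10 d, in percent of the solid substrate charged
- the change that raises the amount of target and solid product together at 10 d, in percent of the solid substrate charged most ("none" if none brings more than 2 percentage points) (Friday's / Tuesday's / Monday's / Wednesday's / none)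
- amount of target and solid product together at 10 d, in percent of the solid substrate charged, after Tuesday's

- Friday's: doubling the amount of partner, all else as stated
- Tuesday's: doubling the solubility in step 4, all else as stated
- Monday's: doubling the solubility in step 1, all else as stated
- Wednesday's: doubling the dissolution coefficient of step 4, all else as stated

Dissolving relaxes with 4.5 × 10⁻⁴ s⁻¹, faster than coupling draws on dissolved substrate at 6.32 × 10⁻⁶ s⁻¹, so I set [dissolved substrate] at saturation and took coupling's coefficient on partner as 0.0472 d⁻¹. The protic impurity begins ahead, at 0.252 d⁻¹. That comparison drifts as the impurity falls, and its half-life with partner held at charge, 0.917 d, is shorter than the time. So I gave the impurity its whole charge, which left 16.2 mM of partner for coupling. On a straight line that partner couples 7.64 mM. Target and isomer relax with half-life 0.184 d, shorter than the time, so target keeps 24.4% of what couples. That gave 6.90% of the charge, and I set the side product aside.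

The weak link was the straight line, since partner falls as it couples. I replaced it with the coupled amount 6.09 mM, meaning the partner beyond the impurity's charge times the fraction that first-order decay at saturation consumes in the time. Target becomes 1.49 mM, less than its solubility, so I expected no solid product and no gain from Tuesday's or Wednesday's. I committed to y = 5.50% and yb = 5.50%. By the same reckoning, doubling partner gives 13.8%, and doubling the solubility in step 1 gives 8.94%, so my choice was Friday's.

The forecast gave 5.9% (range 5% to 6.9%), 5.9% after Tuesday's (range 5% to 6.9%) and Friday's, holding that “no solid product forms”. My figure stood lower than its, and the choice was the same.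

The simulation gave 5.83%, 5.83% after Tuesday's, and Friday's, which gains 7.9 percentage points against 3.3 points for Monday's.

My coupled amount is 22.6% of the charge, and in this flask at 10.0 d target and isomer together stood at 22.7%, beside 1.18% of side product. With the isomerisation struck out, this flask gave 19.5%, the largest single effect, though that covers 15% of what is missing. In the neighbour charged with 11 mM of solid substrate, I reckoned the same coupled amount from the same saturation, which gives 13.5%. That neighbour's computed result was 14.3%, with solid substrate 22.5% still present.

(Its constants stand for no real mixture; the run is a simulation.)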